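**Plan**

- Retrosynthetically, the benzene ring of the target is taken back by two hydrogens to a 4-substituted cyclohex-2-enone. The phenol carbon becomes the ketone carbon and the para carbon becomes the sp3 ring carbon that carries the CH2CH2CO2C26H53 chain.
- This para relation is the enabling feature: the chain-bearing ring carbon is the α-carbon of an aldehyde that already holds the whole ester chain. The ring is therefore cut at the single bond from that carbon to its neighbouring ring CH2 (Michael bond) and at the C=C on its other side (aldol condensation bond). This gives methyl vinyl ketone and hexacosyl 5-oxopentanoate.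
- The aldehyde is traced to a terminal alkene (C=C cleavage), and the ester C–O bond is cut to hex-5-enoic acid and 1-hexacosanol.
- Forward order: the chain is joined first by esterification, the alkene is ozonised, the only ring is built by amine-catalysed Michael addition and aldol condensation, and the enone is dehydrogenated to the phenol.
- Stereochemistry: the target has no stereocentre. The single ring stereocentre made in the annulation is racemic and disappears on aromatisation.

Key step: step 3

Remark: all C26 intermediates are expected to be waxes of low solubility in cold or polar media, so temperatures and solvents are chosen to keep them dissolved.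

**Route**

Step 1
Reactants: 1 hex-5-enoic acid; 2 1-hexacosanol
Product: 3 hexacosyl hex-5-enoate
Conditions: DCC (1.2 equiv), DMAP (10 mol%), CH2Cl2/THF, 35 °C
Reagents that add atoms: none
Why: Steglich esterification, in which the carbodiimide activates the acid as its O-acylisourea and DMAP passes the acyl group to the unhindered primary alcohol, while the terminal alkene is inert and gentle warming keeps the long-chain alcohol in solution.

Step 2
Reactants: 3 hexacosyl hex-5-enoate
Product: 5 hexacosyl 5-oxopentanoate, via secondary ozonide 4 (not isolated)
Conditions: O3/O2, CH2Cl2, −40 °C; then PPh3 (1.2 equiv), −40 °C to rt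
Reagents that add atoms: ozone, [O-][O+]=O
Why: Ozonolysis with reductive work-up, in which ozone adds to the only C=C, the primary ozonide rearranges to the 1,2,4-trioxolane 4, and PPh3 reduces this to the aldehyde without touching the ester; the aldehyde should be used promptly.

Step 3
Reactants: 5 hexacosyl 5-oxopentanoate; 6 methyl vinyl ketone (1.5 equiv)
Product: 9 hexacosyl 3-(4-oxocyclohex-2-en-1-yl)propanoate (racemic), via keto aldehyde 7 (not isolated), via ketol 8 (not isolated)
Conditions: Et2NH (30 mol%), THF, 35 °C; evaporate; then p-TsOH·H2O (10 mol%), toluene, reflux, Dean–Stark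
Reagents that add atoms: none
Why: Et2NH condenses only with the aldehyde of 5 (the ester cannot form an enamine), and the enamine adds through its β-carbon to the unsubstituted terminus of 6, so that hydrolysis of the resulting iminium returns the amine and leaves keto aldehyde 7 with the new C–C bond at the carbon that carries the ester chain. Acid then enolises the methyl ketone toward its CH3 group, and this enol attacks the aldehyde carbonyl in a 6-(enolendo)-exo-trig aldol closure to ketol 8, the only cyclisation open to 7 because every alternative would give a four-membered ring; loss of water gives the conjugated enone 9. The closest known reaction type is the secondary-amine-catalysed Michael addition of unmodified aldehydes to vinyl ketones followed by aldol condensation, that is, a Robinson annulation in its Stork enamine form. The one new stereocentre, the ring carbon bearing the chain, arises without control as a racemate, which is acceptable because step 4 flattens it. The selectivity required is mono-alkylation at the aldehyde α-carbon rather than at the ester α-carbon or twice at the same carbon; the first is secured by enamine formation at the aldehyde alone, the second by the lower reactivity of the α-branched aldehyde 7 toward enamine formation and by the small excess of 6.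

Step 4
Reactants: 9 hexacosyl 3-(4-oxocyclohex-2-en-1-yl)propanoate
Product: 11 hexacosyl 3-(4-hydroxyphenyl)propanoate, via dienone 10 (not isolated)
Conditions: Pd(OCOCF3)2 (5 mol%), 2-(dimethylamino)pyridine (10 mol%), p-TsOH (20 mol%), O2 (1 atm), DMSO, 80 °C
Reagents that add atoms: none
Why: Aerobic palladium-catalysed α,β-dehydrogenation, a catalytic relative of the Saegusa–Ito oxidation, in which divalent palladium forms the enolate at the ring CH2 next to the ketone, β-hydride elimination gives the cross-conjugated dienone 10, the ring C–H at the chain-bearing carbon tautomerises to the phenol O–H under the drive of aromaticity, and O2 returns zerovalent palladium to the divalent state.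

**Compound list**

1 | hex-5-enoic acid | C=CCCCC(=O)O | starting material
2 | 1-hexacosanol | CCCCCCCCCCCCCCCCCCCCCCCCCCO | starting material
3 | hexacosyl hex-5-enoate | CCCCCCCCCCCCCCCCCCCCCCCCCCOC(=O)CCCC=C | intermediate
4 | hexacosyl 4-(1,2,4-trioxolan-3-yl)butanoate (secondary ozonide, racemic, not isolated) | CCCCCCCCCCCCCCCCCCCCCCCCCCOC(=O)CCCC1OCOO1 | intermediate
5 | hexacosyl 5-oxopentanoate | CCCCCCCCCCCCCCCCCCCCCCCCCCOC(=O)CCCC=O | intermediate
6 | methyl vinyl ketone (but-3-en-2-one) | CC(=O)C=C | starting material
7 | hexacosyl 4-formyl-7-oxooctanoate (keto aldehyde, racemic, not isolated) | CCCCCCCCCCCCCCCCCCCCCCCCCCOC(=O)CCC(C=O)CCC(C)=O | intermediate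
8 | hexacosyl 3-(2-hydroxy-4-oxocyclohexyl)propanoate (ketol, mixture of racemic diastereomers, not isolated) | CCCCCCCCCCCCCCCCCCCCCCCCCCOC(=O)CCC1CCC(=O)CC1O | intermediate
9 | hexacosyl 3-(4-oxocyclohex-2-en-1-yl)propanoate (racemic) | CCCCCCCCCCCCCCCCCCCCCCCCCCOC(=O)CCC1CCC(=O)C=C1 | intermediate
10 | hexacosyl 3-(4-oxocyclohexa-2,5-dien-1-yl)propanoate (dienone, not isolated) | CCCCCCCCCCCCCCCCCCCCCCCCCCOC(=O)CCC1C=CC(=O)C=C1 | intermediate
11 | hexacosyl 3-(4-hydroxyphenyl)propanoate | CCCCCCCCCCCCCCCCCCCCCCCCCCOC(=O)CCc1ccc(O)cc1 | target

**Step count**

Total steps: 4. Longest linear sequence: 4 steps (1 or 2 → 3 → 5 → 9 → 11).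

**Steps most likely to fail, with fallbacks**

Step 3. Under catalytic amine, self-aldol condensation of the aldehyde and polymerisation of the vinyl ketone may outrun the conjugate addition, or a second Michael addition may occur at the same carbon. The fallback uses a stoichiometric, preformed enamine. It sets out from 5, which is condensed with pyrrolidine (1.2 equiv) over 4 Å molecular sieves in toluene to give the enamine hexacosyl (E)-5-(pyrrolidin-1-yl)pent-4-enoate F1. F1 is treated with 6 in toluene at 0 °C to rt; aldehyde enamines are expected to give the [4+2] adduct hexacosyl 3-[6-methyl-2-(pyrrolidin-1-yl)-3,4-dihydro-2H-pyran-3-yl]propanoate F2. Hydrolysis of F2 with aqueous AcOH/NaOAc buffer should release pyrrolidine and give the keto aldehyde. The fallback returns to the route at 7, which is closed to 9 with p-TsOH in refluxing toluene as in the second stage of step 3.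

Step 4. The wax may dissolve poorly in DMSO, so that the palladium catalyst aggregates to inactive metal before turnover is complete and the reaction stalls at the enone. The fallback is a stoichiometric selenoxide elimination. It sets out from 9, which is deprotonated at the ring CH2 next to the ketone with LiN(iPr)2 (1.05 equiv) in dilute THF at −78 °C. The ketone is enolised kinetically ahead of the less acidic ester. The enolate is trapped with PhSeBr to give hexacosyl 3-[4-oxo-5-(phenylselanyl)cyclohex-2-en-1-yl]propanoate F3. Oxidation with H2O2 and pyridine in CH2Cl2 at 0 °C should give the selenoxide hexacosyl 3-[4-oxo-5-(phenylseleninyl)cyclohex-2-en-1-yl]propanoate F4, which undergoes syn elimination on warming to rt. The fallback returns to the route at 10, which tautomerises to 11.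

Step 2. The waxy alkene may precipitate at low temperature and leave ozonide formation incomplete, or the aldehyde may be over-oxidised to the acid during ozonisation and work-up. The fallback is a dihydroxylation followed by glycol cleavage at room temperature. It sets out from 3, which is dihydroxylated with OsO4 (2 mol%) and N-methylmorpholine N-oxide in THF/t-BuOH/water at rt to give hexacosyl 5,6-dihydroxyhexanoate F5 (racemic). F5 is cleaved with NaIO4 on silica gel in CH2Cl2 at rt. The fallback returns to the route at 5.

**Further compounds**

F1 | step 3 | hexacosyl (E)-5-(pyrrolidin-1-yl)pent-4-enoate | CCCCCCCCCCCCCCCCCCCCCCCCCCOC(=O)CC/C=C/N1CCCC1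
F2 | step 3 | hexacosyl 3-[6-methyl-2-(pyrrolidin-1-yl)-3,4-dihydro-2H-pyran-3-yl]propanoate (mixture of racemic diastereomers) | CCCCCCCCCCCCCCCCCCCCCCCCCCOC(=O)CCC1CC=C(C)OC1N1CCCC1
F3 | step 4 | hexacosyl 3-[4-oxo-5-(phenylselanyl)cyclohex-2-en-1-yl]propanoate (mixture of racemic diastereomers) | CCCCCCCCCCCCCCCCCCCCCCCCCCOC(=O)CCC1CC([Se]c2ccccc2)C(=O)C=C1
F4 | step 4 | hexacosyl 3-[4-oxo-5-(phenylseleninyl)cyclohex-2-en-1-yl]propanoate (mixture of stereoisomers, not isolated) | CCCCCCCCCCCCCCCCCCCCCCCCCCOC(=O)CCC1CC([Se](=O)c2ccccc2)C(=O)C=C1
F5 | step 2 | hexacosyl 5,6-dihydroxyhexanoate (racemic) | CCCCCCCCCCCCCCCCCCCCCCCCCCOC(=O)CCCC(O)CO
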